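**Plan**
- Retrosynthesis: cut the O1–C2 bond of the pyranone ring (back to a 2'-oxygenated chalcone epoxide), then remove the oxirane oxygen (E-enone), then cut Cα=Cβ (aldol: acetophenone plus benzaldehyde), and last the three aryl–prenyl bonds (Stille: one aryl iodide, two aryl bromides).
- Forward: rings A and B are bought as arenes, MOM-protected and prenylated; the halves are joined by Claisen–Schmidt condensation, the enone is epoxidised, and the heterocyclic ring, the only ring that is made, is closed last with loss of all three MOM groups.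
- Enabling feature: C2–C3 of the pyranone is a β-aryloxy-α-hydroxy ketone, i.e. the anti adduct of the ring-A oxygen O1 and OH across a chalcone C=C. C2 is benzylic and para to the B-ring oxygen, and O1 sits on ring A ortho to the C4 carbonyl, so a trans-oxirane spanning C2/C3 can be opened 6-endo by O1.
- Stereochemistry: C3 comes from the catalyst-controlled Juliá–Colonna epoxidation (α-carbon R); C2 comes from stereospecific inversion at the β-carbon during ring closure, which gives the 2,3-trans (2R,3R) flavanonol.
- Only a nucleophilic oxidant and base-free Pd couplings are used, so the three prenyl C=C bonds never meet an electrophilic oxidant.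

Key step: step 8

Assumption: the facial selectivity of poly-L-leucine established for simple chalcones [(2R,3S)-epoxide] is taken to hold for enone 8; poly-D-leucine would be used if the opposite sense were found.

**Route**

Step 1
Reactants: 1 1-(2,4-dihydroxyphenyl)ethan-1-one
Product: 2 1-(2,4-dihydroxy-3-iodophenyl)ethan-1-one
Conditions: I2 (0.4 equiv), HIO3 (0.2 equiv), EtOH–H2O, 35 °C
Reagents that add atoms: iodine, II; iodic acid, OI(=O)=O
Why: Oxidative electrophilic aromatic iodination should enter C3, the position ortho to both hydroxyls that has enol character through the C3=C4–OH bond fixation imposed by the chelated 2-hydroxy ketone, and the limited iodine charge restrains a second iodination at C5.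

Step 2
Reactants: 2 1-(2,4-dihydroxy-3-iodophenyl)ethan-1-one
Product: 3 1-[3-iodo-2,4-bis(methoxymethoxy)phenyl]ethan-1-one
Conditions: NaH (2.2 equiv), MOMCl (2.4 equiv), DMF, 0 °C to rt
Reagents that add atoms: chloromethyl methyl ether (MOMCl), COCCl
Why: Williamson-type O-alkylation of the bis-phenoxide with the reactive α-chloro ether, in which NaH in DMF breaks the 2-OH···O=C chelate so that the hindered 2-hydroxyl is etherified too, while the limited base charge keeps the methyl ketone from enolising.

Step 3
Reactants: 3 1-[3-iodo-2,4-bis(methoxymethoxy)phenyl]ethan-1-one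
Product: 4 1-[2,4-bis(methoxymethoxy)-3-(3-methylbut-2-en-1-yl)phenyl]ethan-1-one
Conditions: tributyl(prenyl)stannane (1.3 equiv), Pd(PPh3)4 (5 mol %), DMF, 95 °C
Reagents that add atoms: tributyl(3-methylbut-2-en-1-yl)stannane, CCCC[Sn](CCCC)(CCCC)CC=C(C)C
Why: Stille coupling, in which oxidative addition to the C–I bond, transmetalation of the allyl-type stannane and reductive elimination through the unsubstituted CH2 terminus should give the linear prenyl arene, the fully substituted γ-terminus being disfavoured between two ortho OMOM groups, while the base-free conditions spare the methyl ketone and the acetals.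

Step 4
Reactants: 5 3,5-dibromo-4-hydroxybenzaldehyde
Product: 6 3,5-dibromo-4-(methoxymethoxy)benzaldehyde
Conditions: NaH (1.1 equiv), MOMCl (1.2 equiv), THF–DMF, 0 °C to rt
Reagents that add atoms: chloromethyl methyl ether (MOMCl), COCCl
Why: Williamson-type O-alkylation of the acidic 2,6-dibromophenoxide, with a non-enolisable aldehyde that is inert to NaH.

Step 5
Reactants: 6 3,5-dibromo-4-(methoxymethoxy)benzaldehyde
Product: 7 4-(methoxymethoxy)-3,5-bis(3-methylbut-2-en-1-yl)benzaldehyde
Conditions: tributyl(prenyl)stannane (2.5 equiv), Pd(PPh3)4 (5 mol %), DMF, 100 °C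
Reagents that add atoms: tributyl(3-methylbut-2-en-1-yl)stannane, CCCC[Sn](CCCC)(CCCC)CC=C(C)C
Why: Twofold Stille coupling at two C–Br bonds that each carry only one ortho substituent and are activated by the formyl group, with coupling through the CH2 terminus of the stannane and neutral conditions that leave the aldehyde alone.

Step 6
Reactants: 4 1-[2,4-bis(methoxymethoxy)-3-(3-methylbut-2-en-1-yl)phenyl]ethan-1-one; 7 4-(methoxymethoxy)-3,5-bis(3-methylbut-2-en-1-yl)benzaldehyde
Product: 8 (E)-1-[2,4-bis(methoxymethoxy)-3-(3-methylbut-2-en-1-yl)phenyl]-3-[4-(methoxymethoxy)-3,5-bis(3-methylbut-2-en-1-yl)phenyl]prop-2-en-1-one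
Conditions: KOH, EtOH–H2O, rt
Reagents that add atoms: none
Why: Claisen–Schmidt condensation in which only 4 can form an enolate and only 7 is a non-enolisable aldehyde, E1cB dehydration gives the E-enone, and the 2'-O-MOM group blocks oxa-Michael closure to a racemic flavanone.

Step 7
Reactants: 8 (E)-1-[2,4-bis(methoxymethoxy)-3-(3-methylbut-2-en-1-yl)phenyl]-3-[4-(methoxymethoxy)-3,5-bis(3-methylbut-2-en-1-yl)phenyl]prop-2-en-1-one
Product: 9 [(2R,3S)-3-[4-(methoxymethoxy)-3,5-bis(3-methylbut-2-en-1-yl)phenyl]oxiran-2-yl][2,4-bis(methoxymethoxy)-3-(3-methylbut-2-en-1-yl)phenyl]methanone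
Conditions: poly-L-leucine (immobilised), urea–H2O2, DBU, THF, rt
Reagents that add atoms: hydrogen peroxide (as its urea adduct), OO
Why: Juliá–Colonna epoxidation (a Weitz–Scheffer nucleophilic epoxidation inside the polyleucine helix), in which hydroperoxide adds to the enone β-carbon on the face selected by hydrogen bonding to the N-terminal NH groups and the enolate closes the oxirane by 3-exo-tet displacement of hydroxide, which keeps the trans geometry, sets the α-carbon as R (the future C3) and the β-carbon as S, and leaves the electron-rich prenyl alkenes untouched because the oxidant is a nucleophile.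

Step 8
Reactants: 9 [(2R,3S)-3-[4-(methoxymethoxy)-3,5-bis(3-methylbut-2-en-1-yl)phenyl]oxiran-2-yl][2,4-bis(methoxymethoxy)-3-(3-methylbut-2-en-1-yl)phenyl]methanone
Product: 12 (2R,3R)-3,7-dihydroxy-2-[4-hydroxy-3,5-bis(3-methylbut-2-en-1-yl)phenyl]-8-(3-methylbut-2-en-1-yl)-2,3-dihydro-4H-chromen-4-one, via 2'-hydroxy epoxide 10 (not isolated), via bis-MOM flavanonol 11 (not isolated)
Conditions: 3 M aq. HCl, MeOH–THF, 45 °C
Reagents that add atoms: none
Why: Acid cleaves the MOM acetals by oxocarbenium formation and methanol capture, the chelated 2'-O-MOM group expected first, and the freed 2'-hydroxyl (the future O1, held ortho to the ketone) attacks the protonated oxirane at its benzylic carbon anti to the departing oxygen, after which the two remaining MOM groups are lost. The closest known reaction type is the acid-mediated deprotective cyclisation of 2'-(alkoxymethoxy)chalcone epoxides to trans-flavanonols, the stepwise acid counterpart of the Algar–Flynn–Oyamada reaction. The pyranone ring closes by a 6-endo-tet epoxide opening that forms the O1–C2 bond, whereas the competing 5-exo-tet attack at the carbonyl-bearing carbon would give a 2-(α-hydroxybenzyl)benzofuran-3-one. C2 is set by inversion at the epoxide β-carbon (S to R) and C3 is the epoxide α-carbon carried over with its C–O bond intact (R), so the (2R,3R)-trans relationship follows from the trans-epoxide; should the opening drift towards a benzylic cation, closure anti to the C3 substituent should still lead to the diequatorial 2,3-trans ring. The step needs 6-endo regioselectivity, which the substrate secures because the β-carbon is benzylic and para to the B-ring oxygen and so carries the developing positive charge, while the α-carbon is deactivated by the adjacent carbonyl. It also needs the three prenyl groups and the α-ketol to survive, which dilute methanolic HCl at moderate temperature should allow because trisubstituted alkenes are protonated far more slowly than acetals and epoxides.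

**Compound list**
1 | 1-(2,4-dihydroxyphenyl)ethan-1-one | CC(=O)c1ccc(O)cc1O | starting material
2 | 1-(2,4-dihydroxy-3-iodophenyl)ethan-1-one | CC(=O)c1ccc(O)c(I)c1O | intermediate
3 | 1-[3-iodo-2,4-bis(methoxymethoxy)phenyl]ethan-1-one | CC(=O)c1ccc(OCOC)c(I)c1OCOC | intermediate
4 | 1-[2,4-bis(methoxymethoxy)-3-(3-methylbut-2-en-1-yl)phenyl]ethan-1-one | CC(=O)c1ccc(OCOC)c(CC=C(C)C)c1OCOC | intermediate
5 | 3,5-dibromo-4-hydroxybenzaldehyde | O=Cc1cc(Br)c(O)c(Br)c1 | starting material
6 | 3,5-dibromo-4-(methoxymethoxy)benzaldehyde | COCOc1c(Br)cc(C=O)cc1Br | intermediate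
7 | 4-(methoxymethoxy)-3,5-bis(3-methylbut-2-en-1-yl)benzaldehyde | COCOc1c(CC=C(C)C)cc(C=O)cc1CC=C(C)C | intermediate
8 | (E)-1-[2,4-bis(methoxymethoxy)-3-(3-methylbut-2-en-1-yl)phenyl]-3-[4-(methoxymethoxy)-3,5-bis(3-methylbut-2-en-1-yl)phenyl]prop-2-en-1-one | COCOc1ccc(C(=O)/C=C/c2cc(CC=C(C)C)c(OCOC)c(CC=C(C)C)c2)c(OCOC)c1CC=C(C)C | intermediate
9 | [(2R,3S)-3-[4-(methoxymethoxy)-3,5-bis(3-methylbut-2-en-1-yl)phenyl]oxiran-2-yl][2,4-bis(methoxymethoxy)-3-(3-methylbut-2-en-1-yl)phenyl]methanone | COCOc1ccc(C(=O)[C@@H]2O[C@H]2c3cc(CC=C(C)C)c(OCOC)c(CC=C(C)C)c3)c(OCOC)c1CC=C(C)C | intermediate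
10 | [(2R,3S)-3-[4-(methoxymethoxy)-3,5-bis(3-methylbut-2-en-1-yl)phenyl]oxiran-2-yl][2-hydroxy-4-(methoxymethoxy)-3-(3-methylbut-2-en-1-yl)phenyl]methanone (2'-hydroxy epoxide) | COCOc1ccc(C(=O)[C@@H]2O[C@H]2c3cc(CC=C(C)C)c(OCOC)c(CC=C(C)C)c3)c(O)c1CC=C(C)C | intermediate
11 | (2R,3R)-3-hydroxy-7-(methoxymethoxy)-2-[4-(methoxymethoxy)-3,5-bis(3-methylbut-2-en-1-yl)phenyl]-8-(3-methylbut-2-en-1-yl)-2,3-dihydro-4H-chromen-4-one (bis-MOM flavanonol) | CC(C)=CCc1cc([C@H]2Oc3c(ccc(OCOC)c3CC=C(C)C)C(=O)[C@@H]2O)cc(CC=C(C)C)c1OCOC | intermediate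
12 | (2R,3R)-3,7-dihydroxy-2-[4-hydroxy-3,5-bis(3-methylbut-2-en-1-yl)phenyl]-8-(3-methylbut-2-en-1-yl)-2,3-dihydro-4H-chromen-4-one | CC(C)=CCc1cc([C@H]2Oc3c(ccc(O)c3CC=C(C)C)C(=O)[C@@H]2O)cc(CC=C(C)C)c1O | target

**Summary**
Total steps: 8. Longest linear sequence: 6 (steps 1, 2, 3, 6, 7, 8).

**Steps most likely to fail**

Step 8. The benzylic C–O bond of the electron-rich oxirane may ionise before the 2'-hydroxyl is free, which would lead to solvent capture, a 1,2-aroyl shift or erosion of the trans relationship. The acid may also drive hydroalkoxylation of the ortho-prenyl phenols to chromans. The fallback puts the prenyl groups on after ring closure. It sets out from 3 and 6, which are condensed (KOH, EtOH) to (E)-3-[3,5-dibromo-4-(methoxymethoxy)phenyl]-1-[3-iodo-2,4-bis(methoxymethoxy)phenyl]prop-2-en-1-one F1. Juliá–Colonna epoxidation as in step 7 should give [(2R,3S)-3-[3,5-dibromo-4-(methoxymethoxy)phenyl]oxiran-2-yl][3-iodo-2,4-bis(methoxymethoxy)phenyl]methanone F2. Methanolic HCl then closes the ring to (2R,3R)-2-(3,5-dibromo-4-hydroxyphenyl)-3,7-dihydroxy-8-iodo-2,3-dihydro-4H-chromen-4-one F3; no prenyl group is present in the acid step, and the bromine atoms make ring B a poorer cation stabiliser. A threefold Stille coupling of F3 with tributyl(prenyl)stannane (Pd2(dba)3, P(t-Bu)3, DMF, 80–100 °C), which tolerates the free hydroxyls, comes back to the route at 12.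

Step 7. Conjugate addition of hydroperoxide to the electron-rich, ortho-disubstituted aryl enone may be slow, and uncatalysed background epoxidation would then erode the facial selectivity. The fallback builds the oxirane by C–C bond formation instead of oxygen transfer. It sets out from 4, whose lithium enolate (LiHMDS, THF, −78 °C) is chlorinated with TsCl to 2-chloro-1-[2,4-bis(methoxymethoxy)-3-(3-methylbut-2-en-1-yl)phenyl]ethan-1-one F4. An asymmetric Darzens reaction of F4 with 7 under a cinchona-alkaloid-derived quaternary ammonium phase-transfer catalyst (LiOH·H2O, CH2Cl2, 0 °C) proceeds by aldol addition and 3-exo-tet closure to the trans-epoxy ketone. The catalyst pseudoenantiomer is chosen for the (2R,3S) sense, and the sequence comes back to the route at 9.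

Step 3. Oxidative addition and transmetalation at the doubly ortho-substituted C–I bond may be slow, with competing protodeiodination or coupling through the γ-terminus of the stannane. The fallback uses direct nuclear prenylation instead of halogenation and cross-coupling. It sets out from 1, which is C-alkylated at C3 as its phenoxide in water (prenyl bromide, aq. KOH, rt) to 1-[2,4-dihydroxy-3-(3-methylbut-2-en-1-yl)phenyl]ethan-1-one F5. F5 is separated from its O-alkyl and C5 isomers, and bis-MOM protection (NaH, MOMCl, DMF) comes back to the route at 4.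

Further compounds
F1 | step 8 | (E)-3-[3,5-dibromo-4-(methoxymethoxy)phenyl]-1-[3-iodo-2,4-bis(methoxymethoxy)phenyl]prop-2-en-1-one | COCOc1ccc(C(=O)/C=C/c2cc(Br)c(OCOC)c(Br)c2)c(OCOC)c1I
F2 | step 8 | [(2R,3S)-3-[3,5-dibromo-4-(methoxymethoxy)phenyl]oxiran-2-yl][3-iodo-2,4-bis(methoxymethoxy)phenyl]methanone | COCOc1ccc(C(=O)[C@@H]2O[C@H]2c3cc(Br)c(OCOC)c(Br)c3)c(OCOC)c1I
F3 | step 8 | (2R,3R)-2-(3,5-dibromo-4-hydroxyphenyl)-3,7-dihydroxy-8-iodo-2,3-dihydro-4H-chromen-4-one | Oc1c(Br)cc([C@H]2Oc3c(ccc(O)c3I)C(=O)[C@@H]2O)cc1Br
F4 | step 7 | 2-chloro-1-[2,4-bis(methoxymethoxy)-3-(3-methylbut-2-en-1-yl)phenyl]ethan-1-one | O=C(CCl)c1ccc(OCOC)c(CC=C(C)C)c1OCOC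
F5 | step 3 | 1-[2,4-dihydroxy-3-(3-methylbut-2-en-1-yl)phenyl]ethan-1-one | CC(=O)c1ccc(O)c(CC=C(C)C)c1O
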